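The flavone is cut at three ring C bonds, O1–C8a, C4–C4a and O1–C2. This gives a ring A aryne (C4a≡C8a) and a ring B arylpropiolic acid. The feature exploited is that O1 and the C4 carbonyl are ortho neighbours on ring A. C4a is flanked by the C5 oxygen and C8a only by C8–H, so the C5 ether polarises the aryne. In one operation the aryne inserts into the acid's C–O bond (oxygen to C8a, acyl to C4a) and the freed phenoxide closes the pyrone. The precursor is an ortho-silylaryl triflate built from a mirror-symmetric 3,5-dibenzyloxy-4-methoxyphenol. Sulfation of the single free 4'-OH and global reductive unmasking finish the synthesis.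

Key step: step 9

Remark: the free hydrogen sulfate as drawn is taken as the target, so the route ends with an ammonium-for-proton exchange; because aryl hydrogen sulfates hydrolyse in warm acid, the ammonium salt made one step earlier is the form to store.

Step 1
Reactants: 1 methyl 3,5-dihydroxy-4-methoxybenzoate
Product: 2 methyl 3,5-bis(benzyloxy)-4-methoxybenzoate
Conditions: BnBr (2.4 equiv), K2CO3, DMF, 60 °C
Reagents that add atoms: benzyl bromide, BrCc1ccccc1
Why: Williamson ether synthesis on two equivalent phenols, with the purchased 4-methoxy group already marking the future 6-OMe as different from the 5- and 7-oxygens.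

Step 2
Reactants: 2 methyl 3,5-bis(benzyloxy)-4-methoxybenzoate
Product: 3 [3,5-bis(benzyloxy)-4-methoxyphenyl]methanol
Conditions: LiAlH4, THF, 0 °C → rt
Reagents that add atoms: none
Why: Hydride reduction of an aryl ester to the benzylic alcohol leaves the ethers untouched and is chosen over a one-step partial reduction, which tends to over-reduce aromatic esters.

Step 3
Reactants: 3 [3,5-bis(benzyloxy)-4-methoxyphenyl]methanol
Product: 4 3,5-bis(benzyloxy)-4-methoxybenzaldehyde
Conditions: activated MnO2 (excess), CH2Cl2, rt
Reagents that add atoms: none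
Why: Heterogeneous MnO2 oxidation is selective for activated benzylic alcohols and should stop cleanly at the aldehyde.

Step 4
Reactants: 4 3,5-bis(benzyloxy)-4-methoxybenzaldehyde
Product: 6 3,5-bis(benzyloxy)-4-methoxyphenol, via aryl formate 5 (not isolated)
Conditions: mCPBA, CH2Cl2, 0 °C → rt; aq. NaHCO3/Na2S2O3 wash, solvent swap; K2CO3 (0.2 equiv), MeOH, rt, argon
Reagents that add atoms: mCPBA, OOC(=O)c1cccc(Cl)c1
Why: Baeyer–Villiger oxidation with a Dakin-type outcome, in which the electron-rich aryl group (pushed by the para methoxy oxygen) migrates in the Criegee adduct rather than hydride, followed by base-catalysed methanolysis of the formate.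

Step 5
Reactants: 6 3,5-bis(benzyloxy)-4-methoxyphenol
Product: 7 2-bromo-3,5-bis(benzyloxy)-4-methoxyphenol
Conditions: NBS (1.0 equiv), CH2Cl2, −78 → 0 °C, dark
Reagents that add atoms: N-bromosuccinimide, O=C1CCC(=O)N1Br
Why: Electrophilic aromatic bromination in which the para position is blocked and the two ortho carbons are related by the mirror plane, so one equivalent of NBS at low temperature can give only one monobromide.

Step 6
Reactants: 7 2-bromo-3,5-bis(benzyloxy)-4-methoxyphenol
Product: 11 3,5-bis(benzyloxy)-4-methoxy-2-(trimethylsilyl)phenyl trifluoromethanesulfonate, via silyl ether 8 (not isolated), via aryllithium 9 (not isolated), via lithium silylphenoxide 10 (not isolated)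
Conditions: HMDS, THF, 70 °C, volatiles removed in vacuo in the same flask; n-BuLi (1.1 equiv), THF, −78 °C; Tf2O, −78 → 0 °C
Reagents that add atoms: hexamethyldisilazane, C[Si](C)(C)N[Si](C)(C)C; triflic anhydride, O=S(=O)(OS(=O)(=O)C(F)(F)F)C(F)(F)F
Why: O-silylation, bromine–lithium exchange (far faster at −78 °C than benzylic deprotonation) and a 1,3 O→C silyl shift (retro-Brook rearrangement) put silicon on the carbon that carried bromine, and the phenoxide so released is trapped as the triflate.

Step 7
Reactants: 12 4-iodophenol
Product: 13 1-iodo-4-(methoxymethoxy)benzene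
Conditions: MOMCl, i-Pr2NEt, CH2Cl2, 0 °C → rt
Reagents that add atoms: chloromethyl methyl ether, COCCl
Why: O-alkylation of the phenol to a methoxymethyl acetal, a group that withstands amine bases and hot fluoride and is orthogonal to the benzyl ethers of ring A.

Step 8
Reactants: 13 1-iodo-4-(methoxymethoxy)benzene; 14 propiolic acid
Product: 15 3-[4-(methoxymethoxy)phenyl]propiolic acid
Conditions: Pd(PPh3)4 (2.5 mol %), DBU (2.5 equiv), DMSO, 30 °C; cold aq. KHSO4, rapid extraction
Reagents that add atoms: none
Why: Copper-free Sonogashira (Heck–Cassar) alkynylation of an aryl iodide by the propiolate on zerovalent palladium, in which omitting CuI and staying near room temperature should suppress protodecarboxylation of the product, a second coupling and Glaser dimerisation.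

Step 9
Reactants: 11 3,5-bis(benzyloxy)-4-methoxy-2-(trimethylsilyl)phenyl trifluoromethanesulfonate; 15 3-[4-(methoxymethoxy)phenyl]propiolic acid
Product: 18 5,7-bis(benzyloxy)-6-methoxy-2-[4-(methoxymethoxy)phenyl]-4H-chromen-4-one, via aryne 16 (not isolated), via hydroxyaryl ynone 17 (not isolated)
Conditions: 15 (1.5 equiv) pre-stirred with CsF (5 equiv), THF, rt; then 11, 125 °C, sealed tube
Reagents that add atoms: none
Why: Fluoride strips the silyl group of 11 and triflate leaves from the neighbouring carbon, releasing aryne 16 (C4a≡C8a in flavone numbering). The selectivity needed is oxygen at C8a and acyl at C4a, and the C5 benzyloxy group secures it: its inductive pull distorts the triple bond so that the remote, unhindered C8a is the electrophilic end, and it stabilises the negative charge that develops on C4a when the carboxylate of 15 adds. The aryl anion then attacks the adjacent ester carbonyl (4-exo-trig) and the strained four-membered alkoxide opens by C–O scission, which amounts to insertion of the aryne into the acid C–O bond and leaves the phenoxide of ynone 17. This phenoxide adds to the alkyne carbon C2 in a 6-endo-dig oxa-Michael closure of ring C, the mode preferred over 5-exo-dig in aprotic media. The closest known reaction type is the CsF-mediated coupling of ortho-silylaryl triflates with carboxylic acids to ortho-hydroxyaryl ketones, which runs on to flavones with arylpropiolic acids. Heat, slow aryne release from sparingly soluble CsF and an excess of fully deprotonated acid disfavour simple protonation of the aryl anion and O-arylation of the product phenoxide, and no stereocentre is formed.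

Step 10
Reactants: 18 5,7-bis(benzyloxy)-6-methoxy-2-[4-(methoxymethoxy)phenyl]-4H-chromen-4-one
Product: 19 5,7-bis(benzyloxy)-2-(4-hydroxyphenyl)-6-methoxy-4H-chromen-4-one
Conditions: HCl (1.25 M in MeOH), THF, 40 °C
Reagents that add atoms: none
Why: Acid-catalysed acetal exchange with methanol (MOM cleavage) runs under conditions too mild for aryl benzyl ethers and exposes the 4'-OH as the only free hydroxyl.

Step 11
Reactants: 19 5,7-bis(benzyloxy)-2-(4-hydroxyphenyl)-6-methoxy-4H-chromen-4-one
Product: 20 4-[5,7-bis(benzyloxy)-6-methoxy-4-oxo-4H-chromen-2-yl]phenyl 2,2,2-trichloroethyl sulfate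
Conditions: Cl3CCH2OSO2Cl (1.5 equiv), Et3N, DMAP (0.2 equiv), THF, 0 °C → rt
Reagents that add atoms: 2,2,2-trichloroethyl chlorosulfate, ClS(=O)(=O)OCC(Cl)(Cl)Cl
Why: DMAP-catalysed sulfuryl transfer from the chlorosulfate to the only phenol present gives a neutral, chromatographable sulfate diester with no regiochemical question.

Step 12
Reactants: 20 4-[5,7-bis(benzyloxy)-6-methoxy-4-oxo-4H-chromen-2-yl]phenyl 2,2,2-trichloroethyl sulfate
Product: 21 ammonium 4-(5,7-dihydroxy-6-methoxy-4-oxo-4H-chromen-2-yl)phenyl sulfate
Conditions: 10% Pd/C, HCO2NH4 (excess), MeOH/THF, rt, monitored; reversed-phase (C18) chromatography, H2O/MeOH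
Reagents that add atoms: ammonium formate, O=C[O-].[NH4+]
Why: Catalytic transfer hydrogenolysis cleaves both O-benzyl bonds and triggers reductive fragmentation of the trichloroethyl ester, while the formate buffer holds the aryl sulfate as its stable ammonium salt and room temperature should spare the C2–C3 double bond.

Step 13
Reactants: 21 ammonium 4-(5,7-dihydroxy-6-methoxy-4-oxo-4H-chromen-2-yl)phenyl sulfate
Product: 22 hispidulin 4'-sulfate, 4-(5,7-dihydroxy-6-methoxy-4-oxo-4H-chromen-2-yl)phenyl hydrogen sulfate
Conditions: polystyrene-sulfonic acid resin (H+ form), H2O/MeOH, 0–5 °C; immediate freeze-drying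
Reagents that add atoms: none
Why: Cation exchange on a strongly acidic resin swaps ammonium for a proton, and working cold with immediate freeze-drying limits acid hydrolysis of the aryl sulfate.

Compound list
1 | methyl 3,5-dihydroxy-4-methoxybenzoate | COC(=O)c1cc(O)c(OC)c(O)c1 | starting material
2 | methyl 3,5-bis(benzyloxy)-4-methoxybenzoate | COC(=O)c1cc(OCc2ccccc2)c(OC)c(OCc2ccccc2)c1 | intermediate
3 | [3,5-bis(benzyloxy)-4-methoxyphenyl]methanol | OCc1cc(OCc2ccccc2)c(OC)c(OCc2ccccc2)c1 | intermediate
4 | 3,5-bis(benzyloxy)-4-methoxybenzaldehyde | COc1c(OCc2ccccc2)cc(C=O)cc1OCc1ccccc1 | intermediate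
5 | 3,5-bis(benzyloxy)-4-methoxyphenyl formate (carried on crude) | COc1c(OCc2ccccc2)cc(OC=O)cc1OCc1ccccc1 | intermediate
6 | 3,5-bis(benzyloxy)-4-methoxyphenol | COc1c(OCc2ccccc2)cc(O)cc1OCc1ccccc1 | intermediate
7 | 2-bromo-3,5-bis(benzyloxy)-4-methoxyphenol | COc1c(OCc2ccccc2)cc(O)c(Br)c1OCc1ccccc1 | intermediate
8 | [3,5-bis(benzyloxy)-2-bromo-4-methoxyphenoxy]trimethylsilane (formed in the flask) | COc1c(OCc2ccccc2)cc(O[Si](C)(C)C)c(Br)c1OCc1ccccc1 | intermediate
9 | [2,4-bis(benzyloxy)-3-methoxy-6-(trimethylsilyloxy)phenyl]lithium (formed in the flask) | COc1c(OCc2ccccc2)cc(O[Si](C)(C)C)c([Li])c1OCc1ccccc1 | intermediate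
10 | lithium 3,5-bis(benzyloxy)-4-methoxy-2-(trimethylsilyl)phenoxide (formed in the flask) | COc1c(OCc2ccccc2)cc([O-])c([Si](C)(C)C)c1OCc1ccccc1.[Li+] | intermediate
11 | 3,5-bis(benzyloxy)-4-methoxy-2-(trimethylsilyl)phenyl trifluoromethanesulfonate | COc1c(OCc2ccccc2)cc(OS(=O)(=O)C(F)(F)F)c([Si](C)(C)C)c1OCc1ccccc1 | intermediate
12 | 4-iodophenol | Oc1ccc(I)cc1 | starting material
13 | 1-iodo-4-(methoxymethoxy)benzene | COCOc1ccc(I)cc1 | intermediate
14 | propiolic acid | C#CC(=O)O | starting material
15 | 3-[4-(methoxymethoxy)phenyl]propiolic acid | COCOc1ccc(C#CC(=O)O)cc1 | intermediate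
16 | 3,5-bis(benzyloxy)-4-methoxybenzyne, triple bond C1≡C2 (formed in the flask) | COC1=C(OCc2ccccc2)C#CC=C1OCc1ccccc1 | intermediate
17 | 1-[2,4-bis(benzyloxy)-6-hydroxy-3-methoxyphenyl]-3-[4-(methoxymethoxy)phenyl]prop-2-yn-1-one (present in the flask as its caesium phenoxide) | COCOc1ccc(C#CC(=O)c2c(O)cc(OCc3ccccc3)c(OC)c2OCc2ccccc2)cc1 | intermediate
18 | 5,7-bis(benzyloxy)-6-methoxy-2-[4-(methoxymethoxy)phenyl]-4H-chromen-4-one | COc1c(OCc2ccccc2)cc2oc(-c3ccc(OCOC)cc3)cc(=O)c2c1OCc1ccccc1 | intermediate
19 | 5,7-bis(benzyloxy)-2-(4-hydroxyphenyl)-6-methoxy-4H-chromen-4-one | COc1c(OCc2ccccc2)cc2oc(-c3ccc(O)cc3)cc(=O)c2c1OCc1ccccc1 | intermediate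
20 | 4-[5,7-bis(benzyloxy)-6-methoxy-4-oxo-4H-chromen-2-yl]phenyl 2,2,2-trichloroethyl sulfate | COc1c(OCc2ccccc2)cc2oc(-c3ccc(OS(=O)(=O)OCC(Cl)(Cl)Cl)cc3)cc(=O)c2c1OCc1ccccc1 | intermediate
21 | ammonium 4-(5,7-dihydroxy-6-methoxy-4-oxo-4H-chromen-2-yl)phenyl sulfate | COc1c(O)cc2oc(-c3ccc(OS(=O)(=O)[O-])cc3)cc(=O)c2c1O.[NH4+] | intermediate
22 | hispidulin 4'-sulfate | COc1c(O)cc2oc(-c3ccc(OS(=O)(=O)O)cc3)cc(=O)c2c1O | target

Total step count: 13.
Longest linear sequence: 11 steps (steps 1–6 and 9–13). The ring B branch (steps 7–8) is two steps.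

Steps most likely to fail

1. Step 9 (aryne insertion and ring closure). Three things may go wrong. The aryl anion may be protonated before the acyl group migrates, the propiolate may lose CO2 at 125 °C, or part of the phenoxide may close in the 5-exo mode. The fallback sets out from bromophenol 7 and acid 15 and comes back at flavone 18. It makes the C4a–C4 bond by acylating an aryllithium instead of going through an aryne. Acid 15 is activated with carbonyldiimidazole and treated with MeNHOMe·HCl to give N-methoxy-N-methyl-3-[4-(methoxymethoxy)phenyl]prop-2-ynamide F1. Bromophenol 7 is deprotonated with MeLi and exchanged with t-BuLi (2 equiv) in THF at −78 °C to the dilithiated phenoxide F2. This adds to F1 (Weinreb ketone synthesis), and aqueous quench releases ynone 17, this time isolated. Diethylamine in DMF adds to the triple bond to give the enaminone F3, whose double-bond geometry is labile and of no consequence. Addition–elimination by the ortho phenol then expels the amine and gives 18, a path that cannot lead to the five-membered ring.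

2. Step 12 (global reductive unmasking). The C2–C3 bond of the pyrone may be saturated under transfer hydrogenation. The trichloroethyl group may be only partly dechlorinated to an ester that no longer fragments. Cleavage of the crowded 5-O-benzyl group may stall. The fallback sets out from 20 and comes back at 21. It separates the two tasks and avoids palladium. BCl3 with pentamethylbenzene as cation scavenger in CH2Cl2 at −78 °C removes both benzyl groups by Lewis-acid-assisted cleavage, which the acid-stable sulfate diester should tolerate. This gives hispidulin 4'-(2,2,2-trichloroethyl sulfate) F4. Zinc dust with HCO2NH4 in MeOH at rt then fragments the trichloroethyl ester by two-electron reduction, to which the pyrone double bond is inert, and gives 21.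

3. Step 6 (silyl shift and triflation). Benzylic deprotonation may compete with the exchange. Silyl migration to the crowded carbon between two oxygens may be incomplete, or silicon may be lost during handling. The fallback sets out from phenol 6 and comes back at triflate 11, so the bromination of step 5 is bypassed as well. It introduces silicon by directed ortho-metalation. Phenol 6 is carbamoylated (ClC(O)NEt2, NaH, THF) to the N,N-diethylcarbamate F5. s-BuLi/TMEDA in THF at −78 °C removes the proton between the carbamate and a benzyloxy group (the two such sites are equivalent) to give the ortho-lithiated carbamate F6. TMSCl quenches this to the ortho-silyl carbamate F7. LiAlH4 in THF cleaves the carbamate reductively to the silylphenol F8, and Tf2O/pyridine in CH2Cl2 at 0 °C gives 11.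

Further compounds
F1 | step 9 | N-methoxy-N-methyl-3-[4-(methoxymethoxy)phenyl]prop-2-ynamide | COCOc1ccc(C#CC(=O)N(C)OC)cc1
F2 | step 9 | lithium 3,5-bis(benzyloxy)-2-lithio-4-methoxyphenoxide | COc1c(OCc2ccccc2)cc([O-])c([Li])c1OCc1ccccc1.[Li+]
F3 | step 9 | (E)-1-[2,4-bis(benzyloxy)-6-hydroxy-3-methoxyphenyl]-3-(diethylamino)-3-[4-(methoxymethoxy)phenyl]prop-2-en-1-one | CCN(CC)/C(=C/C(=O)c1c(O)cc(OCc2ccccc2)c(OC)c1OCc1ccccc1)c1ccc(OCOC)cc1
F4 | step 12 | 4-(5,7-dihydroxy-6-methoxy-4-oxo-4H-chromen-2-yl)phenyl 2,2,2-trichloroethyl sulfate | COc1c(O)cc2oc(-c3ccc(OS(=O)(=O)OCC(Cl)(Cl)Cl)cc3)cc(=O)c2c1O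
F5 | step 6 | 3,5-bis(benzyloxy)-4-methoxyphenyl N,N-diethylcarbamate | CCN(CC)C(=O)Oc1cc(OCc2ccccc2)c(OC)c(OCc2ccccc2)c1
F6 | step 6 | 3,5-bis(benzyloxy)-2-lithio-4-methoxyphenyl N,N-diethylcarbamate | CCN(CC)C(=O)Oc1cc(OCc2ccccc2)c(OC)c(OCc2ccccc2)c1[Li]
F7 | step 6 | 3,5-bis(benzyloxy)-4-methoxy-2-(trimethylsilyl)phenyl N,N-diethylcarbamate | CCN(CC)C(=O)Oc1cc(OCc2ccccc2)c(OC)c(OCc2ccccc2)c1[Si](C)(C)C
F8 | step 6 | 3,5-bis(benzyloxy)-4-methoxy-2-(trimethylsilyl)phenol | COc1c(OCc2ccccc2)cc(O)c([Si](C)(C)C)c1OCc1ccccc1
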